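**Assumption:** the SMILES is taken literally, i.e. (6S,7R,8R,10R) with a cis-fused lactone, in germacrane numbering (C1 ketone, C2=C3 furanone alkene, C4=C5, C6 lactone carbinol, C7, C8 ester carbinol, C9, C10 quaternary, C11=C13, C12 lactone C=O, C14 methyl, C15 CH2OH); this numbering is used throughout.

## Retrosynthetic overview

1. Target ⇐ C15–O desilylation and C8–O tigloylation of hydroxy lactone 23.
2. Ten-membered carbocycle and γ-lactone ⇐ one intramolecular CrCl2 allylation joining the C6 aldehyde carbon to C7, the β-carbon of a 2-(bromomethyl)enoate used as an ester homoenolate equivalent (key bond); the lactone closes on O6 in the same step.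
3. Allyl bromide ⇐ Morita–Baylis–Hillman reaction at the C7 aldehyde, then SN2′ bromination; enal ⇐ oxidation of C6–OH.
4. Furanone (first ring formed) ⇐ γ-hydroxy ynone ⇐ carbonylative Sonogashira coupling of vinyl iodide 5 (from 2-butyne-1,4-diol) with alkyne 12.
5. Alkyne 12 ⇐ proline aldol (sets C8) and chelation-controlled ethynylation (sets C10) from acetone, 2,2-dimethoxyacetaldehyde and HC≡CMgBr.

## Route

**Step 1**
Reactants: 1 2-butyne-1,4-diol
Product: 2 4-[(tert-butyldiphenylsilyl)oxy]but-2-yn-1-ol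
Conditions: NaH (1.0 equiv), THF, 0 °C to rt; TBDPSCl (1.0 equiv)
Reagents that add atoms: tert-butyl(chloro)diphenylsilane (TBDPSCl), CC(C)(C)[Si](Cl)(c1ccccc1)c1ccccc1
Why: O-silylation of the sparingly soluble monosodium alkoxide of a symmetric diol (McDougal monosilylation) stops cleanly at the mono-ether; no stereocentre is involved.

**Step 2**
Reactants: 2 4-[(tert-butyldiphenylsilyl)oxy]but-2-yn-1-ol
Product: 4 (Z)-4-[(tert-butyldiphenylsilyl)oxy]-3-iodobut-2-en-1-ol, via cyclic alkenylaluminate 3 (not isolated)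
Conditions: NaAlH2(OCH2CH2OMe)2, THF, 0 °C; EtOAc; then I2, THF, −78 °C to 0 °C
Reagents that add atoms: iodine, II
Why: hydroxyl-directed trans-hydroalumination of the propargylic alcohol puts aluminium on the distal alkyne carbon inside a five-membered ring, and iodinolysis with retention gives the (Z)-iodide with I cis to CH2OH (the later C3/C6 cis relationship).

**Step 3**
Reactants: 4 (Z)-4-[(tert-butyldiphenylsilyl)oxy]-3-iodobut-2-en-1-ol
Product: 5 (Z)-1-[(tert-butyldimethylsilyl)oxy]-4-[(tert-butyldiphenylsilyl)oxy]-3-iodobut-2-ene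
Conditions: TBSCl, imidazole, CH2Cl2, 0 °C to rt
Reagents that add atoms: tert-butyl(chloro)dimethylsilane (TBSCl), CC(C)(C)[Si](C)(C)Cl
Why: standard silylation of the primary allylic alcohol, needed because a free cis-CH2OH would trap the acylpalladium of step 7 as a butenolide; the olefin geometry is untouched.

**Step 4**
Reactants: 6 acetone; 7 2,2-dimethoxyacetaldehyde (60% aqueous solution)
Product: 8 (R)-4-hydroxy-5,5-dimethoxypentan-2-one
Conditions: L-proline (30 mol%), acetone/DMSO, rt, 24–48 h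
Reagents that add atoms: none
Why: proline-catalysed direct enamine aldol (List–Barbas type) in which the α,α-dialkoxy aldehyde behaves like an α-branched acceptor and the hydrogen-bonded Houk–List transition state delivers the enamine to the Re face, setting C8 as R (expected er about 90:10 or better).

**Step 5**
Reactants: 8 (R)-4-hydroxy-5,5-dimethoxypentan-2-one; 9 ethynylmagnesium bromide (HC≡CMgBr, 3 equiv)
Product: 11 (3R,5R)-6,6-dimethoxy-3-methylhex-1-yne-3,5-diol, via bromomagnesium alkoxide chelate 10 (not isolated)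
Conditions: HC≡CMgBr, THF/CH2Cl2, −78 °C to −20 °C; aq. NH4Cl
Reagents that add atoms: none
Why: chelation-controlled (Cram-chelate) Grignard addition in which the magnesium alkoxide holds the ketone in a six-membered half-chair and the acetylide enters axially, giving the 1,3-anti diol and so the R quaternary centre C10 (expected dr about 5:1, minor epimer removed by chromatography).

**Step 6**
Reactants: 11 (3R,5R)-6,6-dimethoxy-3-methylhex-1-yne-3,5-diol
Product: 12 (3R,5R)-6,6-dimethoxy-5-[(4-methoxybenzyl)oxy]-3-methylhex-1-yn-3-ol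
Conditions: NaH (1.05 equiv), PMBCl, Bu4NI (cat.), THF/DMF, 0 °C
Reagents that add atoms: 4-methoxybenzyl chloride (PMBCl), COc1ccc(CCl)cc1
Why: Williamson etherification occurs at the less hindered secondary alkoxide and leaves the tertiary propargylic alcohol free; the small, coordinating ether blocks O8 from adding to the ynone later and is not a leaving group in the allylmetal step.

**Step 7**
Reactants: 12 (3R,5R)-6,6-dimethoxy-5-[(4-methoxybenzyl)oxy]-3-methylhex-1-yn-3-ol; 5 (Z)-1-[(tert-butyldimethylsilyl)oxy]-4-[(tert-butyldiphenylsilyl)oxy]-3-iodobut-2-ene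
Product: 13 (2Z,7R,9R)-1-[(tert-butyldimethylsilyl)oxy]-3-{[(tert-butyldiphenylsilyl)oxy]methyl}-7-hydroxy-10,10-dimethoxy-9-[(4-methoxybenzyl)oxy]-7-methyldec-2-en-5-yn-4-one
Conditions: PdCl2(PPh3)2 (5 mol%), CuI (5 mol%), Et3N, THF, CO (1 atm), rt
Reagents that add atoms: carbon monoxide, [C-]#[O+]
Why: carbonylative Sonogashira coupling (oxidative addition of the vinyl iodide to zerovalent palladium, CO insertion, alkynyl transfer from copper, reductive elimination) installs C3 as the ynone carbonyl with retention of the Z geometry.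

**Step 8**
Reactants: 13 the γ-hydroxy ynone
Product: 16 (2R)-3-[(2R)-5-{(2Z)-1-[(tert-butyldiphenylsilyl)oxy]-4-hydroxybut-2-en-2-yl}-2-methyl-3-oxo-2,3-dihydrofuran-2-yl]-2-[(4-methoxybenzyl)oxy]propanal, via diethylamino enone 14 (not isolated), via silylated furanone acetal 15 (not isolated)
Conditions: Et2NH, EtOH, rt; then 1 M HCl, THF, rt
Reagents that add atoms: water, O
Why: conjugate addition of Et2NH to the ynone and acid hydrolysis give a 1,3-diketone that cyclodehydrates through the tertiary C10–OH to the 3(2H)-furanone (Jackson–Raphael furanone synthesis), and the same acid then cleaves the primary allylic TBS ether and the dimethyl acetal while PMB and TBDPS ethers survive; C8 and C10 are not touched.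

**Step 9**
Reactants: 16 the furanone aldehyde; 17 methyl acrylate
Product: 18 methyl (4R)-3-hydroxy-4-[(4-methoxybenzyl)oxy]-2-methylidene-5-[(2R)-5-{(2Z)-1-[(tert-butyldiphenylsilyl)oxy]-4-hydroxybut-2-en-2-yl}-2-methyl-3-oxo-2,3-dihydrofuran-2-yl]pentanoate (both C3 epimers)
Conditions: DABCO (1 equiv), methyl acrylate (excess), MeOH, rt, 3–5 d
Reagents that add atoms: none
Why: Morita–Baylis–Hillman reaction of an α-alkoxy aldehyde, a substrate class that reacts without loss of configuration at the α-carbon (C8); the new carbinol (C7) is a mixture, which is irrelevant because it becomes sp2 in step 11.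

**Step 10**
Reactants: 18 the Baylis–Hillman diol
Product: 19 the corresponding (Z)-enal, methyl (4R)-3-hydroxy-4-[(4-methoxybenzyl)oxy]-2-methylidene-5-[(2R)-5-{(2Z)-1-[(tert-butyldiphenylsilyl)oxy]-4-oxobut-2-en-2-yl}-2-methyl-3-oxo-2,3-dihydrofuran-2-yl]pentanoate
Conditions: TEMPO (10 mol%), PhI(OAc)2 (1.1 equiv), CH2Cl2, rt
Reagents that add atoms: none
Why: oxoammonium (TEMPO/PhI(OAc)2) oxidation is strongly selective for the primary allylic C6–OH over the hindered, electron-poor secondary Baylis–Hillman alcohol, and the neutral conditions keep the Z-enal geometry.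

**Step 11**
Reactants: 19 the enal alcohol
Product: 20 methyl (2Z,4R)-2-(bromomethyl)-4-[(4-methoxybenzyl)oxy]-5-[(2R)-5-{(2Z)-1-[(tert-butyldiphenylsilyl)oxy]-4-oxobut-2-en-2-yl}-2-methyl-3-oxo-2,3-dihydrofuran-2-yl]pent-2-enoate
Conditions: NBS, Me2S, CH2Cl2, −20 °C (reagent pre-formed), then 19, to 0 °C
Reagents that add atoms: N-bromosuccinimide, O=C1CCC(=O)N1Br
Why: the Corey–Kim-type bromosulfonium reagent activates the Baylis–Hillman hydroxyl and bromide attacks the methylene carbon (SN2′) to give the thermodynamically preferred (Z)-2-(bromomethyl)enoate (C8 cis to CH2Br); pre-forming the reagent avoids free NBS, which would brominate the furanone C2.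

**Step 12 (key step)**
Reactants: 20 the allylic bromide enal
Product: 22 (6S,7R,8R,10R)-8-O-(4-methoxybenzyl)-15-O-(tert-butyldiphenylsilyl) derivative of the 8-detigloyl target (cis-fused α-methylene-γ-lactone, complete ring system), via hydroxy ester 21 (not isolated)
Conditions: CrCl2 (10 equiv), THF, rt, slow addition of 20 to 2 mM; aq. NH4Cl; then p-TsOH (cat.), CH2Cl2, rt
Reagents that add atoms: none
Why: insertion of divalent chromium into the C–Br bond turns C7, the β-carbon of the enoate and normally an acceptor, into the nucleophilic terminus of a 2-(methoxycarbonyl)allylchromium (an ester homoenolate equivalent), which adds through C7 to the C6 aldehyde in an intramolecular Nozaki–Hiyama-type Barbier allylation of the kind used to close ten-membered germacranolide rings; in the chromium-bridged closed transition state the short C5···C9 tether has to sit gauche on the attacked face, which gives the syn adduct (cis lactone, 6S), and the C8 ether oxygen eclipses the allyl unit toward chromium ("inside") with the tether on the attacked face, which gives 7R relative to the existing 8R centre, after which the chromium alkoxide lactonises onto the methyl ester.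

**Step 13**
Reactants: 22 the macrocyclic lactone PMB ether
Product: 23 (6S,7R,8R,10R)-15-O-(tert-butyldiphenylsilyl)-8-hydroxy lactone (8-detigloyl target, C15 silyl ether)
Conditions: DDQ, CH2Cl2/pH 7 buffer, 0 °C to rt
Reagents that add atoms: none
Why: oxidative cleavage of the 4-methoxybenzyl ether by hydride abstraction and hydrolysis is neutral, so the α-methylene lactone, the furanone and the silyl ether are untouched and no stereocentre is affected.

**Step 14**
Reactants: 23 the 8-hydroxy lactone; 24 tiglic acid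
Product: 25 (6S,7R,8R,10R)-15-O-(tert-butyldiphenylsilyl) ether of the target
Conditions: tiglic acid, 2,4,6-Cl3C6H2COCl, Et3N, toluene, rt; then 23, DMAP, rt
Reagents that add atoms: none
Why: Yamaguchi esterification through the mixed anhydride acylates the hindered secondary C8–OH with retention at C8 and without E/Z isomerisation or deconjugation of the tigloyl group, and acylation of the free hydroxyl outruns translactonisation.

**Step 15**
Reactants: 25 the silyl-protected target
Product: 26 the target, (6S,7R,8R,10R)-8-tigloyloxy-15-hydroxy furanone germacranolide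
Conditions: HF·pyridine, pyridine/THF, 0 °C to rt
Reagents that add atoms: none
Why: buffered fluoride desilylation of the primary allylic TBDPS ether is mildly acidic, so the tiglate, the α-methylene lactone and the furanone survive and no stereocentre is touched.

## Compound list

1 | 2-butyne-1,4-diol | OCC#CCO | starting material
2 | 4-[(tert-butyldiphenylsilyl)oxy]but-2-yn-1-ol | OCC#CCO[Si](c1ccccc1)(c1ccccc1)C(C)(C)C | intermediate
3 | sodium cyclic alkenylaluminate (1-oxa-2-aluminacyclopent-3-ene ate complex, CH2OTBDPS on the Al-bearing carbon, two 2-methoxyethoxy ligands) | [Na+].COCCO[Al-]1(OCCOC)OCC=C1CO[Si](c2ccccc2)(c2ccccc2)C(C)(C)C | intermediate (not isolated)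
4 | (Z)-4-[(tert-butyldiphenylsilyl)oxy]-3-iodobut-2-en-1-ol | OC/C=C(\I)CO[Si](c1ccccc1)(c1ccccc1)C(C)(C)C | intermediate
5 | (Z)-1-[(tert-butyldimethylsilyl)oxy]-4-[(tert-butyldiphenylsilyl)oxy]-3-iodobut-2-ene | CC(C)(C)[Si](C)(C)OC/C=C(\I)CO[Si](c1ccccc1)(c1ccccc1)C(C)(C)C | intermediate
6 | acetone | CC(C)=O | starting material
7 | 2,2-dimethoxyacetaldehyde | COC(OC)C=O | starting material
8 | (R)-4-hydroxy-5,5-dimethoxypentan-2-one | CC(=O)C[C@@H](O)C(OC)OC | intermediate
9 | ethynylmagnesium bromide | C#C[Mg]Br | starting material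
10 | bromomagnesium alkoxide (chelate) of 8 | CC(=O)C[C@@H](O[Mg]Br)C(OC)OC | intermediate (not isolated)
11 | (3R,5R)-6,6-dimethoxy-3-methylhex-1-yne-3,5-diol | C#C[C@@](C)(C[C@@H](O)C(OC)OC)O | intermediate
12 | (3R,5R)-6,6-dimethoxy-5-[(4-methoxybenzyl)oxy]-3-methylhex-1-yn-3-ol | C#C[C@@](C)(C[C@@H](OCc1ccc(OC)cc1)C(OC)OC)O | intermediate
13 | (2Z,7R,9R)-1-[(tert-butyldimethylsilyl)oxy]-3-{[(tert-butyldiphenylsilyl)oxy]methyl}-7-hydroxy-10,10-dimethoxy-9-[(4-methoxybenzyl)oxy]-7-methyldec-2-en-5-yn-4-one | CC(C)(C)[Si](C)(C)OC/C=C(/CO[Si](c1ccccc1)(c1ccccc1)C(C)(C)C)C(=O)C#C[C@](C)(O)C[C@@H](OCc1ccc(OC)cc1)C(OC)OC | intermediate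
14 | diethylamino enone: 13 with Et2NH added across the alkyne (NEt2 on the carbon next to the carbinol, trans to the ketone) | CC(C)(C)[Si](C)(C)OC/C=C(/CO[Si](c1ccccc1)(c1ccccc1)C(C)(C)C)C(=O)/C=C(/N(CC)CC)[C@](C)(O)C[C@@H](OCc1ccc(OC)cc1)C(OC)OC | intermediate (not isolated)
15 | silylated furanone acetal: (2R)-2-methyl-3(2H)-furanone carrying the (R)-3,3-dimethoxy-2-(PMB-oxy)propyl group at C2 and the (Z)-4-(TBSO)-1-(TBDPSO)but-2-en-2-yl group at C5 | CC(C)(C)[Si](C)(C)OC/C=C(/CO[Si](c2ccccc2)(c2ccccc2)C(C)(C)C)C1=CC(=O)[C@@](C)(C[C@@H](OCc2ccc(OC)cc2)C(OC)OC)O1 | intermediate (not isolated)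
16 | (2R)-3-[(2R)-5-{(2Z)-1-[(tert-butyldiphenylsilyl)oxy]-4-hydroxybut-2-en-2-yl}-2-methyl-3-oxo-2,3-dihydrofuran-2-yl]-2-[(4-methoxybenzyl)oxy]propanal | OC/C=C(/CO[Si](c2ccccc2)(c2ccccc2)C(C)(C)C)C1=CC(=O)[C@@](C)(C[C@@H](OCc2ccc(OC)cc2)C=O)O1 | intermediate
17 | methyl acrylate | C=CC(=O)OC | starting material
18 | methyl (4R)-3-hydroxy-4-[(4-methoxybenzyl)oxy]-2-methylidene-5-[(2R)-5-{(2Z)-1-[(tert-butyldiphenylsilyl)oxy]-4-hydroxybut-2-en-2-yl}-2-methyl-3-oxo-2,3-dihydrofuran-2-yl]pentanoate (C3 epimers) | OC/C=C(/CO[Si](c2ccccc2)(c2ccccc2)C(C)(C)C)C1=CC(=O)[C@@](C)(C[C@@H](OCc2ccc(OC)cc2)C(O)C(=C)C(=O)OC)O1 | intermediate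
19 | methyl (4R)-3-hydroxy-4-[(4-methoxybenzyl)oxy]-2-methylidene-5-[(2R)-5-{(2Z)-1-[(tert-butyldiphenylsilyl)oxy]-4-oxobut-2-en-2-yl}-2-methyl-3-oxo-2,3-dihydrofuran-2-yl]pentanoate (C3 epimers) | O=C/C=C(/CO[Si](c2ccccc2)(c2ccccc2)C(C)(C)C)C1=CC(=O)[C@@](C)(C[C@@H](OCc2ccc(OC)cc2)C(O)C(=C)C(=O)OC)O1 | intermediate
20 | methyl (2Z,4R)-2-(bromomethyl)-4-[(4-methoxybenzyl)oxy]-5-[(2R)-5-{(2Z)-1-[(tert-butyldiphenylsilyl)oxy]-4-oxobut-2-en-2-yl}-2-methyl-3-oxo-2,3-dihydrofuran-2-yl]pent-2-enoate | O=C/C=C(/CO[Si](c2ccccc2)(c2ccccc2)C(C)(C)C)C1=CC(=O)[C@@](C)(C[C@@H](OCc2ccc(OC)cc2)/C=C(\CBr)C(=O)OC)O1 | intermediate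
21 | hydroxy ester: ten-membered carbocycle closed (C6–C7), C6–OH free (chromium alkoxide before work-up), methyl 2-propenoate unit on C7, configuration as in 22 | COC(=O)C(=C)[C@H]1[C@@H](O)/C=C(/CO[Si](c3ccccc3)(c3ccccc3)C(C)(C)C)C2=CC(=O)[C@@](C)(C[C@H]1OCc1ccc(OC)cc1)O2 | intermediate (not isolated)
22 | (6S,7R,8R,10R)-8-[(4-methoxybenzyl)oxy]-15-[(tert-butyldiphenylsilyl)oxy] analogue of the target (no tiglate; cis-fused lactone) | C=C1C(=O)O[C@H]2/C=C(/CO[Si](c4ccccc4)(c4ccccc4)C(C)(C)C)C3=CC(=O)[C@@](C)(C[C@@H](OCc4ccc(OC)cc4)[C@@H]12)O3 | intermediate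
23 | (6S,7R,8R,10R)-8-hydroxy-15-[(tert-butyldiphenylsilyl)oxy] lactone | C=C1C(=O)O[C@H]2/C=C(/CO[Si](c4ccccc4)(c4ccccc4)C(C)(C)C)C3=CC(=O)[C@@](C)(C[C@@H](O)[C@@H]12)O3 | intermediate
24 | tiglic acid, (E)-2-methylbut-2-enoic acid | C/C=C(\C)C(=O)O | starting material
25 | (6S,7R,8R,10R)-15-O-(tert-butyldiphenylsilyl) ether of the target | C=C1C(=O)O[C@H]2/C=C(/CO[Si](c4ccccc4)(c4ccccc4)C(C)(C)C)C3=CC(=O)[C@@](C)(C[C@@H](OC(=O)/C(C)=C/C)[C@@H]12)O3 | intermediate
26 | target CNP0269689.6 | C=C1C(=O)O[C@H]2/C=C(/CO)C3=CC(=O)[C@@](C)(C[C@@H](OC(=O)/C(C)=C/C)[C@@H]12)O3 | target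

## Step count and risks

Total steps: 15 (steps 1–3 make the vinyl iodide; steps 4–15 are the main line). Longest linear sequence: 12 steps (4–15, from acetone and 2,2-dimethoxyacetaldehyde).

**Steps most likely to fail**

Step 12 (macrocyclising allylation). The risks are ring strain, which favours oligomers, and facial control at C7. The predicted 7R outcome depends on the C8 ether oxygen sitting "inside"; if the C8 hydrogen sits there instead, the 6,7-bis-epimer of 22 forms. Fallback, from 16 back to 22: a Wittig reaction of 16 with ethyl 3-(trimethylsilyl)-2-(triphenylphosphoranylidene)propanoate (from Ph3P=CHCO2Et and ICH2SiMe3) would give the allylsilane ester ethyl (2Z,4R)-4-[(4-methoxybenzyl)oxy]-2-[(trimethylsilyl)methyl]pent-2-enoate carrying the furanone and the free C6 alcohol F1. MnO2 would oxidise this to the enal allylsilane F2. An intramolecular Hosomi–Sakurai allylation (BF3·OEt2, CH2Cl2, −78 °C, open transition state with its own facial preference, or Bu4NF for the fluoride-triggered variant) followed by acid lactonisation would return to 22. This replaces the bromide/chromium nucleophile, and steps 9–11, by a storable allylsilane with a different activation mode.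

Step 7 (carbonylative Sonogashira). Direct, CO-free enyne coupling and alkyne homocoupling can compete. Fallback, from 4 and 12 back to 13: cyclocarbonylation of iodo alcohol 4 (PdCl2(PPh3)2, CO, K2CO3, THF) would give the butenolide 3-{[(tert-butyldiphenylsilyl)oxy]methyl}furan-2(5H)-one F3. The dilithio derivative of 12 (n-BuLi, 2.1 equiv, THF, −78 °C, BF3·OEt2) would open this lactone at the carbonyl to the C6-hydroxy ynone (in equilibrium with its lactol) F4. Silylation (TBSCl, imidazole) would trap the open form as 13. Here the acyl carbon comes from a lactone and not from an acylpalladium species.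

Step 9 (Morita–Baylis–Hillman). The aldehyde is hindered and α-alkoxy, the reaction takes days, and the amine may erode C8 or add to the acrylate through the free alcohol. Fallback, from 16 directly to 18: a Nozaki–Hiyama–Kishi reaction of 16 with methyl 2-bromoacrylate (CrCl2, NiCl2 cat., DMF, rt) gives the same 2-(hydroxyalkyl)acrylate 18 through an α-acrylate vinylchromium under non-basic conditions, with no new intermediate.

## Further compounds

F1 | step 12 | ethyl (2Z,4R)-4-[(4-methoxybenzyl)oxy]-2-[(trimethylsilyl)methyl]-5-[(2R)-5-{(2Z)-1-[(tert-butyldiphenylsilyl)oxy]-4-hydroxybut-2-en-2-yl}-2-methyl-3-oxo-2,3-dihydrofuran-2-yl]pent-2-enoate | OC/C=C(/CO[Si](c2ccccc2)(c2ccccc2)C(C)(C)C)C1=CC(=O)[C@@](C)(C[C@@H](OCc2ccc(OC)cc2)/C=C(\C[Si](C)(C)C)C(=O)OCC)O1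
F2 | step 12 | ethyl (2Z,4R)-4-[(4-methoxybenzyl)oxy]-2-[(trimethylsilyl)methyl]-5-[(2R)-5-{(2Z)-1-[(tert-butyldiphenylsilyl)oxy]-4-oxobut-2-en-2-yl}-2-methyl-3-oxo-2,3-dihydrofuran-2-yl]pent-2-enoate | O=C/C=C(/CO[Si](c2ccccc2)(c2ccccc2)C(C)(C)C)C1=CC(=O)[C@@](C)(C[C@@H](OCc2ccc(OC)cc2)/C=C(\C[Si](C)(C)C)C(=O)OCC)O1
F3 | step 7 | 3-{[(tert-butyldiphenylsilyl)oxy]methyl}furan-2(5H)-one | O=C1OCC=C1CO[Si](c1ccccc1)(c1ccccc1)C(C)(C)C
F4 | step 7 | (2Z,7R,9R)-3-{[(tert-butyldiphenylsilyl)oxy]methyl}-1,7-dihydroxy-10,10-dimethoxy-9-[(4-methoxybenzyl)oxy]-7-methyldec-2-en-5-yn-4-one | OC/C=C(/CO[Si](c1ccccc1)(c1ccccc1)C(C)(C)C)C(=O)C#C[C@](C)(O)C[C@@H](OCc1ccc(OC)cc1)C(OC)OC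
F0 | step 9 | none | none
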